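**Plan**

- Retrosynthesis: ring D (the quinone ring) is cut at its C(OMe)–CH bond (Claisen) and at the bond between the aryloxy carbon and the alkyl-bearing carbon (Michael). The second bond also belongs to the 18-membered ring, so one [3+3] event opens both rings. Further cuts: acetonyl ether C–O, enoate C=C, the ring B–ring C ethylene bridge (Wittig/H2), the ring A–O–ring B ether (Ullmann).
- Enabling feature: across the lone ring CH, the C–OMe carbon and the neighbouring C=O carbon are 1,3-dioxygenated (a masked cyclohexane-1,3-dione). The C–OAr carbon is alpha to that carbonyl and the alkyl-bearing carbon is beta to the C–OMe carbon. Ring D is therefore an α-aryloxy acetone (3 C, on the ring C oxygen) plus an enoate (3 C, on the ring A chain).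
- Forward: rings A and B are joined, ring C is attached and the bridge saturated, the enoate and the acetonyl ether are put on the two ends, and one base-mediated cascade closes the macrocycle and ring D. Ring D is then O-methylated, aromatised and oxidised to the para-quinone, and the ring B phenol is unmasked.
- Stereochemistry: the target has no stereocentre; the alkene geometries and the two sp3 centres that appear on the way are erased by hydrogenation or aromatisation.

Key step: step 8

Remark: alkene 6 (E/Z) and the ring D intermediates 13 to 15 (two sp3 centres, racemic diastereomers) are carried as mixtures because steps 4 and 10 remove these elements; their SMILES carry no configuration.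

**Route**

Step 1
Reactants: 1 methyl 3-(4-hydroxyphenyl)propanoate; 2 4-(benzyloxy)-3-bromobenzaldehyde
Product: 3 methyl 3-{4-[2-(benzyloxy)-5-formylphenoxy]phenyl}propanoate
Conditions: CuI (10 mol %), N,N-dimethylglycine hydrochloride (30 mol %), Cs2CO3, 1,4-dioxane, 90 °C
Reagents that add atoms: none
Why: Copper-catalysed Ullmann diaryl ether coupling of the phenoxide of 1 with the electron-poor aryl bromide 2; ester, aldehyde and benzyl ether should be inert under these conditions.

Step 2
Reactants: 4 3-(hydroxymethyl)phenol
Product: 5 (3-hydroxybenzyl)triphenylphosphonium bromide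
Conditions: Ph3P·HBr, MeCN, reflux
Reagents that add atoms: triphenylphosphine hydrobromide, [Br-].[PH+](c1ccccc1)(c1ccccc1)c1ccccc1
Why: Acid-promoted substitution of the benzylic alcohol by triphenylphosphine should give the phosphonium salt directly, with the phenol left unprotected.

Step 3
Reactants: 3 methyl 3-{4-[2-(benzyloxy)-5-formylphenoxy]phenyl}propanoate; 5 (3-hydroxybenzyl)triphenylphosphonium bromide
Product: 6 methyl 3-{4-[2-(benzyloxy)-5-[2-(3-hydroxyphenyl)ethenyl]phenoxy]phenyl}propanoate (E/Z mixture)
Conditions: NaOMe (2.2 equiv), MeOH, rt; aq. HCl work-up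
Reagents that add atoms: none
Why: Wittig olefination of the aryl aldehyde by the semi-stabilised benzylic ylide (the second equivalent of base covers the phenol); methoxide in methanol leaves the methyl ester unchanged, and the alkene geometry does not matter because step 4 saturates it.

Step 4
Reactants: 6 stilbene ester (E/Z mixture)
Product: 7 methyl 3-{4-[2-(benzyloxy)-5-[2-(3-hydroxyphenyl)ethyl]phenoxy]phenyl}propanoate
Conditions: H2 (1 atm), Pd/C, Ph2S (cat.), EtOAc, rt
Reagents that add atoms: none
Why: Heterogeneous hydrogenation of the stilbene; sulfide-poisoned Pd/C should saturate the C=C bond without hydrogenolysis of the benzyl aryl ether.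

Step 5
Reactants: 7 bibenzyl ester
Product: 8 3-{4-[2-(benzyloxy)-5-[2-(3-hydroxyphenyl)ethyl]phenoxy]phenyl}propanal
Conditions: DIBAL-H (2.2 equiv), CH2Cl2, −78 °C; MeOH, aq. Rochelle salt
Reagents that add atoms: none
Why: Partial reduction of the methyl ester by DIBAL-H at low temperature stops at the aldehyde through the stable aluminium hemiacetal; the first equivalent is consumed by the phenol.

Step 6
Reactants: 8 aldehyde; 9 methyl (triphenylphosphoranylidene)acetate
Product: 10 methyl (2E)-5-{4-[2-(benzyloxy)-5-[2-(3-hydroxyphenyl)ethyl]phenoxy]phenyl}pent-2-enoate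
Conditions: CH2Cl2, rt
Reagents that add atoms: none
Why: Wittig olefination with a stabilised ylide should give the (E)-enoate under neutral conditions that tolerate the free phenol.

Step 7
Reactants: 10 (E)-enoate phenol; 11 chloroacetone
Product: 12 methyl (2E)-5-{4-[2-(benzyloxy)-5-{2-[3-(2-oxopropoxy)phenyl]ethyl}phenoxy]phenyl}pent-2-enoate
Conditions: K2CO3, KI (cat.), acetone, reflux
Reagents that add atoms: none
Why: Williamson ether synthesis: the ring C phenoxide (the only acidic OH) displaces halide from the α-halo ketone in an iodide-assisted SN2 reaction.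

Step 8
Reactants: 12 linear keto enoate
Product: 14 macrocyclic cyclohexane-1,3-dione, via macrocyclic keto ester 13 (not isolated)
Conditions: t-BuOK (3 equiv), THF, 0.001 M (12 added by syringe pump), 0 °C to rt; aq. HCl work-up
Reagents that add atoms: none
Why: Proposed new method: t-BuOK generates the thermodynamic enolate at the aryloxy-substituted α-carbon of the methyl ketone (the O-bearing CH2 is markedly more acidic than the CH3), which adds reversibly in 1,4-fashion to the β-carbon of the (E)-enoate and closes the 18-membered ring in an 18-exo-trig mode; the methyl-ketone enolate of the resulting δ-keto ester 13 then attacks the ester carbonyl in a 6-exo-trig Claisen condensation, which forms the bond between the future ring CH and the future C–OMe carbon and expels methoxide. The closest known reaction type is the intermolecular consecutive Michael–Claisen synthesis of 4-substituted cyclohexane-1,3-diones from substituted acetones and α,β-unsaturated esters with t-BuOK; only its use to close a macrocycle is new. The step needs ring closure to outrun oligomerisation and the conjugate addition to start from the O-bearing carbon: high dilution, the reversibility of the Michael step and the irreversible formation of the β-diketonate (which drains all preceding equilibria) serve the first, and the acidifying aryloxy group secures the second. Two stereocentres arise (the O-bearing and the alkyl-bearing ring carbons); they are controlled only by the thermodynamic preference at the epimerisable α-carbon, and both are erased in step 10.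

Step 9
Reactants: 14 macrocyclic cyclohexane-1,3-dione
Product: 15 macrocyclic 3-methoxycyclohex-2-enone (vinylogous methyl ester)
Conditions: Me2SO4, K2CO3, acetone, rt
Reagents that add atoms: dimethyl sulfate, COS(=O)(=O)OC
Why: O-alkylation of the cyclic β-diketone enolate by a hard electrophile; the oxygen on the carbonyl remote from the aryloxy carbon is less hindered and more electron-rich, so the enol ether should form there and the ketone remain next to the aryloxy carbon.

Step 10
Reactants: 15 macrocyclic vinylogous methyl ester
Product: 16 macrocyclic phenol (ring D = 2-aryloxy-3-alkyl-5-methoxyphenol)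
Conditions: Pd(OCOCF3)2 (5 mol %), 2-(dimethylamino)pyridine (10 mol %), TsOH (20 mol %), O2 (1 atm), DMSO, 80 °C
Reagents that add atoms: none
Why: Palladium-catalysed aerobic dehydrogenation of a cyclohexenone (α-palladation, β-hydride elimination, O2 as terminal oxidant) gives a dienone that tautomerises to the phenol; dehydrogenation on either side of the alkyl-bearing carbon leads to the same arene.

Step 11
Reactants: 16 macrocyclic phenol
Product: 17 O-benzyl ether of the target quinone
Conditions: (KSO3)2NO, KH2PO4, acetone–H2O, rt
Reagents that add atoms: potassium nitrosodisulfonate (Fremy's salt), [K+].[K+].[O-]S(=O)(=O)N([O])S(=O)(=O)[O-]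
Why: Teuber oxidation: the nitroxyl radical oxidises the only free phenol and delivers oxygen to its unsubstituted para carbon, which should give the para-quinone with the methoxy and aryloxy groups in place.

Step 12
Reactants: 17 O-benzyl quinone
Product: 19 CNP0332646.0 (target quinone), via macrocyclic hydroquinone 18 (not isolated)
Conditions: H2 (1 atm), Pd/C, EtOAc–MeOH, rt; filter; then air, rt
Reagents that add atoms: none
Why: Hydrogenolysis of the benzyl aryl ether (the quinone is reduced to the hydroquinone on the way) followed by autoxidation of the electron-rich hydroquinone in air should restore the quinone, while the ring B monophenol is not oxidised by air.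

**Compound list**

1 | methyl 3-(4-hydroxyphenyl)propanoate | COC(=O)CCc1ccc(O)cc1 | starting material
2 | 4-(benzyloxy)-3-bromobenzaldehyde | O=Cc1ccc(OCc2ccccc2)c(Br)c1 | starting material
3 | methyl 3-{4-[2-(benzyloxy)-5-formylphenoxy]phenyl}propanoate | COC(=O)CCc1ccc(Oc2cc(C=O)ccc2OCc2ccccc2)cc1 | intermediate
4 | 3-(hydroxymethyl)phenol | OCc1cccc(O)c1 | starting material
5 | (3-hydroxybenzyl)triphenylphosphonium bromide | [Br-].Oc1cccc(C[P+](c2ccccc2)(c2ccccc2)c2ccccc2)c1 | intermediate
6 | methyl 3-{4-[2-(benzyloxy)-5-[2-(3-hydroxyphenyl)ethenyl]phenoxy]phenyl}propanoate, E/Z mixture | COC(=O)CCc1ccc(Oc2cc(C=Cc3cccc(O)c3)ccc2OCc2ccccc2)cc1 | intermediate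
7 | methyl 3-{4-[2-(benzyloxy)-5-[2-(3-hydroxyphenyl)ethyl]phenoxy]phenyl}propanoate | COC(=O)CCc1ccc(Oc2cc(CCc3cccc(O)c3)ccc2OCc2ccccc2)cc1 | intermediate
8 | 3-{4-[2-(benzyloxy)-5-[2-(3-hydroxyphenyl)ethyl]phenoxy]phenyl}propanal | O=CCCc1ccc(Oc2cc(CCc3cccc(O)c3)ccc2OCc2ccccc2)cc1 | intermediate
9 | methyl (triphenylphosphoranylidene)acetate | COC(=O)C=P(c1ccccc1)(c1ccccc1)c1ccccc1 | starting material
10 | methyl (2E)-5-{4-[2-(benzyloxy)-5-[2-(3-hydroxyphenyl)ethyl]phenoxy]phenyl}pent-2-enoate | COC(=O)/C=C/CCc1ccc(Oc2cc(CCc3cccc(O)c3)ccc2OCc2ccccc2)cc1 | intermediate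
11 | chloroacetone | CC(=O)CCl | starting material
12 | methyl (2E)-5-{4-[2-(benzyloxy)-5-{2-[3-(2-oxopropoxy)phenyl]ethyl}phenoxy]phenyl}pent-2-enoate | COC(=O)/C=C/CCc1ccc(Oc2cc(CCc3cccc(OCC(C)=O)c3)ccc2OCc2ccccc2)cc1 | intermediate
13 | macrocyclic δ-keto ester: 18-membered ring in which the carbon bearing the ring C oxygen carries an acetyl group and the adjacent ring carbon carries CH2CO2Me; ring B O-benzyl; diastereomer mixture, racemic | COC(=O)CC1CCc2ccc(cc2)Oc2cc(ccc2OCc2ccccc2)CCc2cccc(c2)OC1C(C)=O | intermediate
14 | macrocyclic 4-aryloxy-5-alkylcyclohexane-1,3-dione (ring D as the dione; ring B O-benzyl); diastereomer mixture, racemic | O=C1CC(=O)C2Oc3cccc(c3)CCc3ccc(OCc4ccccc4)c(c3)Oc3ccc(cc3)CCC2C1 | intermediate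
15 | macrocyclic 3-methoxycyclohex-2-enone (ring D; ketone next to the aryloxy carbon; ring B O-benzyl); diastereomer mixture, racemic | COC1=CC(=O)C2Oc3cccc(c3)CCc3ccc(OCc4ccccc4)c(c3)Oc3ccc(cc3)CCC2C1 | intermediate
16 | macrocyclic phenol (ring D = 2-aryloxy-3-alkyl-5-methoxyphenol; ring B O-benzyl) | COc1cc(O)c2Oc3cccc(c3)CCc3ccc(OCc4ccccc4)c(c3)Oc3ccc(cc3)CCc2c1 | intermediate
17 | O-benzyl ether (ring B) of the target quinone | COC1=CC(=O)C2=C(CCc3ccc(cc3)Oc3cc(ccc3OCc3ccccc3)CCc3cccc(c3)O2)C1=O | intermediate
18 | macrocyclic hydroquinone of the target (ring B phenol free) | COc1cc(O)c2c(c1O)CCc1ccc(cc1)Oc1cc(ccc1O)CCc1cccc(c1)O2 | intermediate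
19 | CNP0332646.0 | COC1=CC(=O)C2=C(CCc3ccc(cc3)Oc3cc(ccc3O)CCc3cccc(c3)O2)C1=O | target

**Summary**

Total step count: 12. Longest linear sequence: 11 steps (steps 1 and 3 to 12); step 2 prepares the phosphonium salt for the convergent union in step 3.

Steps most likely to fail:

1. Step 8 (Proposed new method). Intermolecular conjugate addition may outrun ring closure and give oligomers. The enoate may be deconjugated by γ-deprotonation, or the conjugate addition may start from the methyl side of the ketone. The fallback uses known chemistry and closes the macrocycle at the C–O bond instead. It sets out from 10. Intermolecular consecutive Michael–Claisen annulation of 10 with acetone (t-BuOK, THF, extra base for the phenol) gives the 5-substituted cyclohexane-1,3-dione F1. Acid-catalysed enol ether formation (MeOH, HC(OMe)3, TsOH) gives the single vinylogous methyl ester F2, since the dione is symmetrical. Kinetic α′-enolisation with silylation (LDA, TMSCl, −78 °C, the phenol being silylated in passing) followed by NBS and aqueous work-up gives the trans α′-bromo enone F3. Cs2CO3 in MeCN at high dilution then closes the 18-membered ring by intramolecular Williamson etherification of the ring C phenoxide at the α-bromo ketone. This gives 15, where the route is rejoined before step 10.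

2. Step 9. Methylation may occur at the oxygen next to the aryloxy carbon, or at the carbon between the two carbonyls, so that the wrong vinylogous ester is carried on. The fallback makes the methyl ether regiospecifically at the quinone stage. It sets out from 14. Catalytic dehydrogenation (I2 cat., DMSO, heat) gives the macrocyclic resorcinol F4. Fremy's salt oxidises it to the macrocyclic 2-hydroxy-para-quinone F5; only one hydroxyl has a free para position, and attack through the other converges by tautomerism. O-methylation of the single vinylogous acid (MeI, Ag2O, CHCl3) gives 17, where the route is rejoined before step 12.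

3. Step 10. Palladation of the hindered α-carbon may be slow so that the dehydrogenation stalls. The vinylogous ester may be hydrolysed by the water formed, and the electron-rich phenol may be over-oxidised. The fallback replaces catalytic dehydrogenation by enolate selenenylation and syn-elimination. It sets out from 15. LDA (THF, −78 °C) then PhSeBr gives the α-phenylselanyl ketone F6, with selenium on the aryloxy-bearing carbon and cis to the neighbouring hydrogen. H2O2 with pyridine (CH2Cl2, 0 °C) forms the selenoxide, which eliminates to the dienone; this tautomerises to 16, where the route is rejoined before step 11.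

Further compounds
F1 | step 8 | 5-{2-[4-(2-(benzyloxy)-5-[2-(3-hydroxyphenyl)ethyl]phenoxy)phenyl]ethyl}cyclohexane-1,3-dione | O=C1CC(=O)CC(CCc2ccc(Oc3cc(CCc4cccc(O)c4)ccc3OCc3ccccc3)cc2)C1
F2 | step 8 | 5-{2-[4-(2-(benzyloxy)-5-[2-(3-hydroxyphenyl)ethyl]phenoxy)phenyl]ethyl}-3-methoxycyclohex-2-en-1-one (racemic) | COC1=CC(=O)CC(CCc2ccc(Oc3cc(CCc4cccc(O)c4)ccc3OCc3ccccc3)cc2)C1
F3 | step 8 | trans-6-bromo-5-{2-[4-(2-(benzyloxy)-5-[2-(3-hydroxyphenyl)ethyl]phenoxy)phenyl]ethyl}-3-methoxycyclohex-2-en-1-one (racemic) | COC1=CC(=O)C(Br)C(CCc2ccc(Oc3cc(CCc4cccc(O)c4)ccc3OCc3ccccc3)cc2)C1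
F4 | step 9 | macrocyclic resorcinol (ring D = 4-aryloxy-5-alkylbenzene-1,3-diol; ring B O-benzyl) | Oc1cc(O)c2Oc3cccc(c3)CCc3ccc(OCc4ccccc4)c(c3)Oc3ccc(cc3)CCc2c1
F5 | step 9 | macrocyclic 2-hydroxy-para-quinone (hydroxyl in place of the methoxy group of 17) | OC1=CC(=O)C2=C(CCc3ccc(cc3)Oc3cc(ccc3OCc3ccccc3)CCc3cccc(c3)O2)C1=O
F6 | step 10 | α-phenylselanyl derivative of 15 (selenium on the aryloxy-bearing ring carbon) | COC1=CC(=O)C2([Se]c3ccccc3)Oc3cccc(c3)CCc3ccc(OCc4ccccc4)c(c3)Oc3ccc(cc3)CCC2C1
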